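One ratio carries this flask: the highest target reading over the substrate consumed by the end of the same run. It reads 0.552 in east, 0.535 in north and 0.570 in south, although south holds twice the substrate of east. I carry the mean, 0.552, as the peak share: target at its peak per unit of substrate finally consumed, a peak selectivity. My doubt is that each ratio hangs on two readings, each with a scatter of 0.5 percentage points, and the peak may fall between samplings, but the ratios spread by 6.34% of their mean, and I accept that width.

| flask | substrate | partner | remark | time |
|---|---|---|---|---|
| east | 0.17 M | 0.11 M | run made earlier |  |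
| north | 0.17 M | 0.26 M | run made earlier |  |
| south | 0.34 M | 0.17 M | run made earlier |  |
| flask | 0.17 M | 0.170 M |  | 2.5 d |

| run | time / h | target / % | substrate / % |
|---|---|---|---|
| east | 1.33 | 5.7 | 86.5 |
| east | 2.50 | 10.4 | 82.7 |
| east | 4.00 | 12.0 | 79.3 |
| east | 8.00 | 12.8 | 78.2 |
| east | 12.0 | 10.3 | 77.4 |
| east | 20.0 | 8.8 | 77.2 |
| east | 40.0 | 5.6 | 76.8 |
| north | 1.33 | 9.4 | 78.7 |
| north | 2.50 | 15.0 | 74.3 |
| north | 4.00 | 15.7 | 71.7 |
| north | 8.00 | 16.9 | 69.4 |
| north | 12.0 | 14.5 | 68.6 |
| north | 20.0 | 12.6 | 68.0 |
| north | 40.0 | 7.3 | 68.4 |
| south | 1.33 | 7.1 | 85.2 |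
| south | 3.00 | 12.2 | 81.8 |
| south | 8.00 | 12.1 | 79.8 |
| south | 15.0 | 8.6 | 79.7 |
| south | 40.0 | 4.4 | 78.6 |

(each reading ± 0.5 percentage points)

- the best time, 2.5 d at the latest, for target
- the amount of target, in percent of the substrate charged, at that time



So I need the end state of the flask. At equal substrate charge, east and north show substrate left falling as partner to the power 0.135, which gives 72.4% left here and a peak of 15.2%. Two runs leave the shape of that curve open: a straight line in partner gives 73.4% left and a peak of 14.7%, so the choice moves my peak by 0.50 points, and I hold it between the two. For the time, east and north read highest at 8.00 h, but south does at 3.00 h, so I take the middle of 4.00 h and 8.00 h, 0.250 d.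

The forecast gives 14.5% (13.4% to 15.7%) at 0.25 d (0.16 d to 0.34 d), on the ground that “Peak height goes roughly as partner^0.33”. My first peak stands above it by 0.70 points.

The flask gives 14.7% at 0.241 d.

    2 partner → homo dimer (k = 0.109 M⁻¹ min⁻¹)
    intermediate ⇌ target (K = 5.16, k = 0.0202 min⁻¹)
    intermediate ⇌ isomer of the product (K = 40.0, k = 0.00441 min⁻¹)
    substrate + partner → intermediate + released group (k = 0.0329 M⁻¹ min⁻¹)
    partner + target → over-reaction product (k = 0.0250 M⁻¹ min⁻¹)

This flask ends with 72.4% of its substrate left, so its own peak share is 0.533 against the carried 0.552, and its target has dropped to 4.23% by 2.50 d. The neighbouring flask, charged with 0.10 M of partner, takes the same reckoning: substrate left 77.8%, peak 12.3%. It ends with 77.8% of its substrate left, and its target peaks at 11.9%.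

All runs come from a simulation for an exercise; the scatter is artificial.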